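I start from the late end of the run and ask what D.L over D would stand at once step 2 has balanced.

    L ⇌ Q, rate k1*([L] - [Q]/K1) per volume of the first phase (K1 = 0.33, k1 = 0.0195 s⁻¹)
    D + L ⇌ D.L (K2 = 100 M⁻¹, k2 = 19.6 M⁻¹ s⁻¹)
    L + D.L → L.D.L (k3 = 6.65 M⁻¹ s⁻¹)
    2 L → L2 (k4 = 7.53 M⁻¹ s⁻¹)

D 5.0 mM; Q 2.00 equiv; time 10 s; volume of the second phase over the first 0.50

- violet: doubling the transfer coefficient of step 1, all else as stated
- ochre: doubling the amount of Q, all else as stated

- for a step with 2 of a species take k times the square, and two of it per event
- in the second phase: Q; everything else is in the first
- charges count per volume of the first phase; a concentration in a rate is the amount of a species over the volume of its own phase; every rate counts per litre of the first phase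
- run time (flask): 10 s

1. the D.L standing at 10 s, as a percentage of the D charged
2. the change that raises the amount of D.L at 10 s, in percent of the D charged most ("none" if none brings more than 2 percentage points) (violet / ochre / none)
3. amount of D.L at 10 s, in percent of the D charged, after violet

1. Q and L approach their partition balance with relaxation time 7.26 s. That balance holds 8.58 mM of L, so by 10 s about 6.42 mM has crossed, if nothing spends it.

2. At balance of step 2, D.L over D equals free L times the binding ratio per unit of free L, 0.100 mM⁻¹. The share of D bound, the fractional saturation, is that product over one plus itself. The crossed stock gives 39.1%.

3. High extreme: no L2 forms. Going round once, D.L has taken its L, leaving 4.46 mM, and the share is 30.9%.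

4. Low extreme: L2 also takes its full charge on a straight rise to the crossed stock, 2.07 mM of L. The share is 19.3%.

5. The low extreme charges L2 on a stock larger than the one the round leaves, which pulls it low. Both extremes also take step 2 as balanced, yet the half-life of L by the forward step alone, with D as charged, is 7.1 s in a run of 10 s, so balance may lag, and that pulls both high. With errors on both sides, I estimate that the flask lies between them, though neither extreme is a bound, and I commit to the midpoint, 25.1%.

6. Violet crosses 8.04 mM. The same ladder leaves 5.81 mM and gives 28.6%. Ochre crosses 12.8 mM, more than violet, so I name ochre.

7. The forecast says 21.8% (19% to 25%), below my figure, and 26% (23% to 29.5%) after violet. It names ochre: “doubling Q matches that early L rise and then holds L higher”.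

The flask gives 21.7% at 10.0 s, and 25.3% after violet. The best change is ochre, which gains 9.4 percentage points against 3.6 points for violet. Free L in this flask stands at 3.84 mM then, so the binding ratio gives 0.384, while D.L over D reads 0.286, still below it. The same flask read at 40.0 s holds 1.98 mM of free L, so the ratio gives 0.198, and D.L over D there reads 0.206.

All constants are made up; the flask was simulated.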